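**Plan**

- Retrosynthetic cuts: the three O–Si bonds; then O1–C8a of ring C (aryne closure); then C3–C4 (aldol), giving a ring B/D arylacetyl imide and 3-bromo-4-silyloxybenzaldehyde; then the acetic acid side chain back to the formyl group of 5-hydroxy-2,2-dimethylchromene-6-carbaldehyde; then the pyran of ring D back to 2,4-dihydroxybenzaldehyde and 3-methylbut-2-enal.
- Forward order: ring D is annulated onto ring B first and its carbinol installed (epoxidation, hydride opening). CHO is homologated through vinyl to CH2CO2H. The aldol joins ring A and builds C3–C4. Ring C closes last, and desilylation ends the route.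
- Enabling feature: in ring A the ether oxygen O1 sits on C8a, the next carbon C8 is CH, and C7 beyond it carries oxygen. Bromine on C8 has its only ortho hydrogen on C8a, so an aryne spanning C8–C8a, flanked by the C7 oxygen, accepts the C2 alkoxide at C8a and a proton at C8.
- Stereochemistry: C3'' (R) comes from a Jacobsen epoxidation with the (R,R) catalyst. C3 (R) and C4 (S) come together from an Evans syn aldol with (S)-4-benzyl-2-oxazolidinone (syn in the open chain becomes 3,4-trans in ring C). The ring closure creates no stereocentre.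

Key step: step 13

Remark: the target descriptors are read as (3R,4S) for the isoflavan-4-ol (aryl and hydroxyl trans) and (R) for the ring D carbinol. Locants C2–C8a refer to the isoflavan core, primes to ring B, double primes to ring D. 2-Bromo-4-hydroxybenzaldehyde, used only in a fallback, is assumed to be purchasable.

**Route**

Step 1
Reactants: 1 2,4-dihydroxybenzaldehyde; 2 3-methylbut-2-enal
Product: 4 5-hydroxy-2,2-dimethyl-2H-chromene-6-carbaldehyde, via ortho-quinone methide dienone 3 (not isolated)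
Conditions: pyridine, 140 °C (sealed tube)
Reagents that add atoms: none
Why: Base-mediated condensation of the enal at C3 of the resorcinol ring (the 2-hydroxyl stays hydrogen-bonded to the formyl group, so the 4-hydroxyl is the one that reacts) gives dienone 3, whose oxa-6π electrocyclisation closes the 2H-pyran of ring D, the standard chromene annulation of chelated resorcinol aldehydes.

Step 2
Reactants: 4 5-hydroxy-2,2-dimethyl-2H-chromene-6-carbaldehyde
Product: 5 2,2-dimethyl-5-(triisopropylsilyloxy)-2H-chromene-6-carbaldehyde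
Conditions: TIPSOTf, 2,6-lutidine, CH2Cl2, 0 °C → rt
Reagents that add atoms: triisopropylsilyl triflate, CC(C)[Si](C(C)C)(C(C)C)OS(=O)(=O)C(F)(F)F
Why: Silyl triflate silylation is strong enough for this hydrogen-bonded, doubly flanked phenol, and TIPS is the aryl silyl ether most likely to survive the basic steps ahead.

Step 3
Reactants: 5 2,2-dimethyl-5-(triisopropylsilyloxy)-2H-chromene-6-carbaldehyde
Product: 6 (3R,4R)-3,4-epoxy-2,2-dimethyl-5-(triisopropylsilyloxy)chromane-6-carbaldehyde
Conditions: (R,R)-N,N'-bis(3,5-di-tert-butylsalicylidene)-1,2-cyclohexanediamine manganese chloride [(R,R)-(salen)MnCl, 5 mol %], 4-phenylpyridine N-oxide (20 mol %), aq NaOCl (pH 11.3), CH2Cl2, 0 °C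
Reagents that add atoms: sodium hypochlorite, [Na+].[O-]Cl
Why: Jacobsen–Katsuki epoxidation, for which 2,2-dimethylchromenes with an acceptor para to the ring oxygen are among the best substrates; side-on approach of the cis alkene to the oxo-manganese salen delivers oxygen to one face, the (R,R) catalyst being expected to give the (3R,4R) epoxide and so the C3'' configuration, while the formyl group keeps the benzylic epoxide stable enough to isolate.

Step 4
Reactants: 6 (3R,4R)-3,4-epoxy-2,2-dimethyl-5-(triisopropylsilyloxy)chromane-6-carbaldehyde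
Product: 7 (3R,4R)-3,4-epoxy-2,2-dimethyl-5-(triisopropylsilyloxy)-6-vinylchromane
Conditions: Ph3PCH3Br, t-BuOK, THF, 0 °C
Reagents that add atoms: methyltriphenylphosphonium bromide, C[P+](c1ccccc1)(c1ccccc1)c1ccccc1.[Br-]
Why: Wittig methylenation turns the formyl group into the vinyl group that will be homologated, and the non-stabilised ylide reacts with the aldehyde far faster than with the epoxide at 0 °C.

Step 5
Reactants: 7 (3R,4R)-3,4-epoxy-2,2-dimethyl-5-(triisopropylsilyloxy)-6-vinylchromane
Product: 8 (3R)-2,2-dimethyl-5-(triisopropylsilyloxy)-6-vinylchroman-3-ol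
Conditions: LiAlH4, THF, −20 → 0 °C
Reagents that add atoms: none
Why: Hydride opening of an aryl epoxide by SN2 attack at C4, which is benzylic and activated by the two ortho oxygens while C3 is shielded by the neighbouring quaternary carbon, so the C3–O bond and its configuration are untouched and the styrene is inert to LiAlH4.

Step 6
Reactants: 8 (3R)-2,2-dimethyl-5-(triisopropylsilyloxy)-6-vinylchroman-3-ol
Product: 9 (3R)-2,2-dimethyl-3-(triethylsilyloxy)-5-(triisopropylsilyloxy)-6-vinylchromane
Conditions: TESOTf, 2,6-lutidine, CH2Cl2, −78 → 0 °C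
Reagents that add atoms: triethylsilyl triflate, CC[Si](CC)(CC)OS(=O)(=O)C(F)(F)F
Why: Standard triflate silylation of a hindered secondary alcohol; TES rather than a third TIPS group so that the last step can clear this neopentyl-type ether with mild buffered fluoride.

Step 7
Reactants: 9 (3R)-2,2-dimethyl-3-(triethylsilyloxy)-5-(triisopropylsilyloxy)-6-vinylchromane
Product: 11 2-[(3R)-2,2-dimethyl-3-(triethylsilyloxy)-5-(triisopropylsilyloxy)chroman-6-yl]ethanol, via B-alkyl-9-borabicyclononane 10 (not isolated)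
Conditions: 9-BBN, THF, 0 °C → rt; then NaBO3·4H2O, THF/H2O, rt
Reagents that add atoms: sodium perborate, [Na+].[O-]OB=O
Why: Hydroboration–oxidation, in which 9-BBN places boron on the terminal carbon of the styrene with high anti-Markovnikov selectivity and perborate oxidises the C–B bond without attacking the aryl silyl ether.

Step 8
Reactants: 11 2-[(3R)-2,2-dimethyl-3-(triethylsilyloxy)-5-(triisopropylsilyloxy)chroman-6-yl]ethanol
Product: 13 2-[(3R)-2,2-dimethyl-3-(triethylsilyloxy)-5-(triisopropylsilyloxy)chroman-6-yl]acetic acid, via arylacetaldehyde 12 (not isolated)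
Conditions: TEMPO (20 mol %), PhI(OAc)2 (2.2 equiv), MeCN/pH 7 phosphate buffer, rt
Reagents that add atoms: water, O
Why: Oxoammonium (TEMPO) oxidation with PhI(OAc)2 as terminal oxidant takes the primary alcohol to aldehyde 12 and, through its hydrate, to the acid in one flask; the system is chlorine-free and should spare the electron-rich arene and both silyl ethers.

Step 9
Reactants: 13 2-[(3R)-2,2-dimethyl-3-(triethylsilyloxy)-5-(triisopropylsilyloxy)chroman-6-yl]acetic acid; 14 (S)-4-benzyl-2-oxazolidinone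
Product: 16 (4S)-4-benzyl-3-{2-[(3R)-2,2-dimethyl-3-(triethylsilyloxy)-5-(triisopropylsilyloxy)chroman-6-yl]acetyl}oxazolidin-2-one, via mixed pivalic anhydride 15 (not isolated)
Conditions: PivCl, Et3N, THF, −20 °C; then 14, LiCl, −20 °C → rt
Reagents that add atoms: none
Why: N-acylation of the oxazolidinone through the mixed pivalic anhydride under LiCl/Et3N activation, the usual strong-base-free way to make arylacetyl imides.

Step 10
Reactants: 17 3-bromo-4-hydroxybenzaldehyde
Product: 18 3-bromo-4-(triisopropylsilyloxy)benzaldehyde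
Conditions: TIPSCl, imidazole, DMF, rt
Reagents that add atoms: triisopropylsilyl chloride, CC(C)[Si](Cl)(C(C)C)C(C)C
Why: Routine silylation of an acidic phenol; this silyloxy group later serves as the inductively stabilising C7 oxygen beside the aryne.

Step 11
Reactants: 16 (4S)-4-benzyl-3-{2-[(3R)-2,2-dimethyl-3-(triethylsilyloxy)-5-(triisopropylsilyloxy)chroman-6-yl]acetyl}oxazolidin-2-one; 18 3-bromo-4-(triisopropylsilyloxy)benzaldehyde
Product: 20 (4S)-4-benzyl-3-{(2S,3S)-3-[3-bromo-4-(triisopropylsilyloxy)phenyl]-3-hydroxy-2-[(3R)-2,2-dimethyl-3-(triethylsilyloxy)-5-(triisopropylsilyloxy)chroman-6-yl]propanoyl}oxazolidin-2-one, via Z-dibutylboron enolate 19 (not isolated)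
Conditions: Bu2BOTf, i-Pr2NEt, CH2Cl2, −78 → 0 °C; then 18, −78 → 0 °C; pH 7 buffer, MeOH, 30% H2O2, 0 °C
Reagents that add atoms: none
Why: Evans syn aldol, in which soft enolisation gives the Z boron enolate 19 and a closed chair transition state with the auxiliary carbonyl turned away and the benzyl group blocking one face lets the (S) auxiliary set (2S,3S), which is C3 (R) and C4 (S) of the isoflavan with aryl and hydroxyl trans after ring closure.

Step 12
Reactants: 20 the syn aldol imide of step 11
Product: 21 (1S,2R)-1-[3-bromo-4-(triisopropylsilyloxy)phenyl]-2-[(3R)-2,2-dimethyl-3-(triethylsilyloxy)-5-(triisopropylsilyloxy)chroman-6-yl]propane-1,3-diol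
Conditions: LiBH4, MeOH (1.1 equiv), THF, 0 °C
Reagents that add atoms: none
Why: Reductive cleavage of the imide with LiBH4 gives the primary alcohol that will become O1 and returns the oxazolidinone, the low temperature guarding against retro-aldol of the α-aryl aldolate.

Step 13
Reactants: 21 (1S,2R)-1-[3-bromo-4-(triisopropylsilyloxy)phenyl]-2-[(3R)-2,2-dimethyl-3-(triethylsilyloxy)-5-(triisopropylsilyloxy)chroman-6-yl]propane-1,3-diol
Product: 23 (3R,4S)-3-[(3R)-2,2-dimethyl-3-(triethylsilyloxy)-5-(triisopropylsilyloxy)chroman-6-yl]-7-(triisopropylsilyloxy)chroman-4-ol, via dilithium aryne dialkoxide 22 (not isolated)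
Conditions: LiTMP (5 equiv, from TMPH and n-BuLi), THF (0.01 M), −78 → −40 °C; sat. aq NH4Cl at −78 °C
Reagents that add atoms: none
Why: Excess LiTMP first forms the dilithium dialkoxide and then removes the hydrogen on C8a, the only hydrogen ortho to bromine (acidified by Br and the meta silyloxy group and held near the base by the neighbouring benzylic alkoxide), and loss of LiBr gives aryne 22 across C8–C8a. The primary C2 alkoxide adds to C8a in a 6-exo-dig closure onto the in-plane π bond, forming O1–C8a and ring C; the closest known reaction type is the intramolecular addition of alkoxides and amines to arynes generated from haloarenes with lithium amides or NaNH2 (benzyne cyclisation to chromans and indolines). Three selectivities are needed: the site of aryne formation is fixed by the single ortho hydrogen (an amide base does no Br–Li exchange), the site of addition by the three-atom tether from C4a and by the C7 oxygen, which inductively stabilises the aryl anion left at C8, and the choice of alkoxide by ring size, since the C4 alkoxide could only form a four-membered ring. The C8 anion is protonated by TMPH or on quench, so the net result is cine-substitution of bromine at C8 by oxygen at C8a. No stereocentre is formed or touched, the hindered amide and high dilution disfavour intermolecular capture, and the low temperature should keep the ortho-silyloxy aryllithium from oxygen-to-carbon silyl migration.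

Step 14
Reactants: 23 (3R,4S)-3-[(3R)-2,2-dimethyl-3-(triethylsilyloxy)-5-(triisopropylsilyloxy)chroman-6-yl]-7-(triisopropylsilyloxy)chroman-4-ol
Product: 24 (3R,4S)-3-[(3R)-3,5-dihydroxy-2,2-dimethylchroman-6-yl]chromane-4,7-diol (CNP0271781.1)
Conditions: TBAF, AcOH (1:1, 5 equiv), THF, 0 °C → rt
Reagents that add atoms: none
Why: Fluoride desilylation of two aryl and one alkyl silyl ether, with acetic acid buffering the phenoxides so that the 4-hydroxyl para to the freed C7 phenol is not expelled (quinone methide, pterocarpan closure by the 2'-hydroxyl) and no stereocentre is disturbed.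

**Compound list**

1 | 2,4-dihydroxybenzaldehyde | O=Cc1ccc(O)cc1O | starting material
2 | 3-methylbut-2-enal | CC(C)=CC=O | starting material
3 | ortho-quinone methide dienone from condensation at C3 | O=C1C=CC(C=O)=C(O)C1=CC=C(C)C | intermediate, not isolated
4 | 5-hydroxy-2,2-dimethyl-2H-chromene-6-carbaldehyde | CC1(C)C=Cc2c(O1)ccc(C=O)c2O | intermediate
5 | 2,2-dimethyl-5-(triisopropylsilyloxy)-2H-chromene-6-carbaldehyde | CC1(C)C=Cc2c(O1)ccc(C=O)c2O[Si](C(C)C)(C(C)C)C(C)C | intermediate
6 | (3R,4R)-3,4-epoxy-2,2-dimethyl-5-(triisopropylsilyloxy)chromane-6-carbaldehyde | CC1(C)Oc2ccc(C=O)c(O[Si](C(C)C)(C(C)C)C(C)C)c2[C@H]3O[C@@H]13 | intermediate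
7 | (3R,4R)-3,4-epoxy-2,2-dimethyl-5-(triisopropylsilyloxy)-6-vinylchromane | CC1(C)Oc2ccc(C=C)c(O[Si](C(C)C)(C(C)C)C(C)C)c2[C@H]3O[C@@H]13 | intermediate
8 | (3R)-2,2-dimethyl-5-(triisopropylsilyloxy)-6-vinylchroman-3-ol | CC1(C)Oc2ccc(C=C)c(O[Si](C(C)C)(C(C)C)C(C)C)c2C[C@H]1O | intermediate
9 | (3R)-2,2-dimethyl-3-(triethylsilyloxy)-5-(triisopropylsilyloxy)-6-vinylchromane | CC1(C)Oc2ccc(C=C)c(O[Si](C(C)C)(C(C)C)C(C)C)c2C[C@H]1O[Si](CC)(CC)CC | intermediate
10 | B-(2-arylethyl)-9-borabicyclo[3.3.1]nonane from 9 | CC1(C)Oc2ccc(CCB3C4CCCC3CCC4)c(O[Si](C(C)C)(C(C)C)C(C)C)c2C[C@H]1O[Si](CC)(CC)CC | intermediate, not isolated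
11 | 2-[(3R)-2,2-dimethyl-3-(triethylsilyloxy)-5-(triisopropylsilyloxy)chroman-6-yl]ethanol | CC1(C)Oc2ccc(CCO)c(O[Si](C(C)C)(C(C)C)C(C)C)c2C[C@H]1O[Si](CC)(CC)CC | intermediate
12 | 2-[(3R)-2,2-dimethyl-3-(triethylsilyloxy)-5-(triisopropylsilyloxy)chroman-6-yl]acetaldehyde | CC1(C)Oc2ccc(CC=O)c(O[Si](C(C)C)(C(C)C)C(C)C)c2C[C@H]1O[Si](CC)(CC)CC | intermediate, not isolated
13 | 2-[(3R)-2,2-dimethyl-3-(triethylsilyloxy)-5-(triisopropylsilyloxy)chroman-6-yl]acetic acid | CC1(C)Oc2ccc(CC(=O)O)c(O[Si](C(C)C)(C(C)C)C(C)C)c2C[C@H]1O[Si](CC)(CC)CC | intermediate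
14 | (S)-4-benzyl-2-oxazolidinone | O=C1N[C@@H](Cc2ccccc2)CO1 | starting material
15 | mixed pivalic anhydride of acid 13 | CC1(C)Oc2ccc(CC(=O)OC(=O)C(C)(C)C)c(O[Si](C(C)C)(C(C)C)C(C)C)c2C[C@H]1O[Si](CC)(CC)CC | intermediate, not isolated
16 | (4S)-4-benzyl-3-{2-[(3R)-2,2-dimethyl-3-(triethylsilyloxy)-5-(triisopropylsilyloxy)chroman-6-yl]acetyl}oxazolidin-2-one | CC1(C)Oc2ccc(CC(=O)N3[C@@H](Cc4ccccc4)COC3=O)c(O[Si](C(C)C)(C(C)C)C(C)C)c2C[C@H]1O[Si](CC)(CC)CC | intermediate
17 | 3-bromo-4-hydroxybenzaldehyde | O=Cc1ccc(O)c(Br)c1 | starting material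
18 | 3-bromo-4-(triisopropylsilyloxy)benzaldehyde | O=Cc1ccc(O[Si](C(C)C)(C(C)C)C(C)C)c(Br)c1 | intermediate
19 | (Z)-dibutylboron enolate of imide 16 | CC1(C)Oc2ccc(/C=C(\OB(CCCC)CCCC)N3[C@@H](Cc4ccccc4)COC3=O)c(O[Si](C(C)C)(C(C)C)C(C)C)c2C[C@H]1O[Si](CC)(CC)CC | intermediate, not isolated
20 | (4S)-4-benzyl-3-{(2S,3S)-3-[3-bromo-4-(triisopropylsilyloxy)phenyl]-3-hydroxy-2-[(3R)-2,2-dimethyl-3-(triethylsilyloxy)-5-(triisopropylsilyloxy)chroman-6-yl]propanoyl}oxazolidin-2-one | CC1(C)Oc2ccc([C@@H]([C@H](O)c3ccc(O[Si](C(C)C)(C(C)C)C(C)C)c(Br)c3)C(=O)N3[C@@H](Cc4ccccc4)COC3=O)c(O[Si](C(C)C)(C(C)C)C(C)C)c2C[C@H]1O[Si](CC)(CC)CC | intermediate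
21 | (1S,2R)-1-[3-bromo-4-(triisopropylsilyloxy)phenyl]-2-[(3R)-2,2-dimethyl-3-(triethylsilyloxy)-5-(triisopropylsilyloxy)chroman-6-yl]propane-1,3-diol | CC1(C)Oc2ccc([C@@H]([C@H](O)c3ccc(O[Si](C(C)C)(C(C)C)C(C)C)c(Br)c3)CO)c(O[Si](C(C)C)(C(C)C)C(C)C)c2C[C@H]1O[Si](CC)(CC)CC | intermediate
22 | dilithium dialkoxide of the C8–C8a aryne derived from 21 | CC1(C)Oc2ccc([C@@H]([C@H]([O-])C3=CC=C(O[Si](C(C)C)(C(C)C)C(C)C)C#C3)C[O-])c(O[Si](C(C)C)(C(C)C)C(C)C)c2C[C@H]1O[Si](CC)(CC)CC.[Li+].[Li+] | intermediate, not isolated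
23 | (3R,4S)-3-[(3R)-2,2-dimethyl-3-(triethylsilyloxy)-5-(triisopropylsilyloxy)chroman-6-yl]-7-(triisopropylsilyloxy)chroman-4-ol | CC1(C)Oc2ccc([C@@H]3COc4cc(O[Si](C(C)C)(C(C)C)C(C)C)ccc4[C@H]3O)c(O[Si](C(C)C)(C(C)C)C(C)C)c2C[C@H]1O[Si](CC)(CC)CC | intermediate
24 | (3R,4S)-3-[(3R)-3,5-dihydroxy-2,2-dimethylchroman-6-yl]chromane-4,7-diol | CC1(C)Oc2ccc([C@@H]3COc4cc(O)ccc4[C@H]3O)c(O)c2C[C@H]1O | target

**Step count and risks**

Total steps: 14. Longest linear sequence: 13 steps (1 to 24 through steps 1–9 and 11–14); step 10 is a one-step side branch.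

Steps most likely to fail:

Step 13 (aryne ring closure). Metalation may not stay at C8a (ring B or benzylic positions can compete). The hindered amide, or a hydride from the alkoxide carbon, may trap the aryne before oxygen does. The aryllithium left at C8 may pull the neighbouring silyl group from oxygen to carbon on warming. The fallback forms the same O1–C8a bond by metal-catalysed C–O coupling and sets out from imide 16. 2-Bromo-4-hydroxybenzaldehyde F1 is silylated (TIPSCl, imidazole, DMF) to 2-bromo-4-(triisopropylsilyloxy)benzaldehyde F2. The boron aldol of step 11, run with F2 in place of 18, should give the syn aldol imide F3, and LiBH4 as in step 12 the diol F4, which carries bromine on the future C8a. Intramolecular Buchwald etherification (Pd(OAc)2, 2-(di-tert-butylphosphino)-1,1'-binaphthyl, Cs2CO3, toluene, 70 °C) should then close the six-membered ring through the primary alcohol, the secondary one being limited to a four-membered ring. The route is rejoined at 23.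

Step 3 (asymmetric epoxidation). Oxygen transfer may be slow and poorly face-selective, because the bulky silyloxy group sits peri to C4 and the formyl group deactivates the alkene. The aryl silyl ether may also be partly hydrolysed at pH 11. The fallback sets C3'' by reagent-controlled ketone reduction and sets out from 5. Dimethyldioxirane (acetone, 0 °C) gives the racemic epoxy aldehyde F5. Methylenation as in step 4 gives the racemic vinyl epoxide F6, and LiAlH4 as in step 5 the racemic chroman-3-ol F7. Dess–Martin periodinane oxidises this to 2,2-dimethyl-5-(triisopropylsilyloxy)-6-vinylchroman-3-one F8. Corey–Bakshi–Shibata reduction with the (S)-B-methyl oxazaborolidine and catecholborane (toluene, −78 °C, conditions that leave the styrene alone) should deliver hydride so that the quaternary C2 side acts as the large group. This gives the (R)-alcohol, and the route is rejoined at 8.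

Step 5 (hydride opening of the vinyl epoxide). Once the formyl group is gone the epoxide is electron-rich. Ionisation at C4 assisted by the lithium or aluminium centre, followed by hydride shift, would give the chroman-3-one and, after unselective reduction, eroded enantiopurity. Hydride may also enter at C3. The fallback cleaves the benzylic C–O bond by hydrogenolysis while the ring still carries the formyl group and sets out from 6. H2 (1 atm), Pd/C, EtOAc with a trace of Et3N should give (3R)-3-hydroxy-2,2-dimethyl-5-(triisopropylsilyloxy)chromane-6-carbaldehyde F9, since only the benzylic C4–O bond can be hydrogenolysed and C3 keeps its configuration. TESOTf/2,6-lutidine then gives the triethylsilyl ether F10. Methylenation (Ph3PCH3Br, t-BuOK, THF, 0 °C) rejoins the route at 9.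

**Further compounds**

F1 | step 13 | 2-bromo-4-hydroxybenzaldehyde (purchased) | O=Cc1ccc(O)cc1Br
F2 | step 13 | 2-bromo-4-(triisopropylsilyloxy)benzaldehyde | O=Cc1ccc(O[Si](C(C)C)(C(C)C)C(C)C)cc1Br
F3 | step 13 | (4S)-4-benzyl-3-{(2S,3S)-3-[2-bromo-4-(triisopropylsilyloxy)phenyl]-3-hydroxy-2-[(3R)-2,2-dimethyl-3-(triethylsilyloxy)-5-(triisopropylsilyloxy)chroman-6-yl]propanoyl}oxazolidin-2-one | CC1(C)Oc2ccc([C@@H]([C@H](O)c3ccc(O[Si](C(C)C)(C(C)C)C(C)C)cc3Br)C(=O)N3[C@@H](Cc4ccccc4)COC3=O)c(O[Si](C(C)C)(C(C)C)C(C)C)c2C[C@H]1O[Si](CC)(CC)CC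
F4 | step 13 | (1S,2R)-1-[2-bromo-4-(triisopropylsilyloxy)phenyl]-2-[(3R)-2,2-dimethyl-3-(triethylsilyloxy)-5-(triisopropylsilyloxy)chroman-6-yl]propane-1,3-diol | CC1(C)Oc2ccc([C@@H]([C@H](O)c3ccc(O[Si](C(C)C)(C(C)C)C(C)C)cc3Br)CO)c(O[Si](C(C)C)(C(C)C)C(C)C)c2C[C@H]1O[Si](CC)(CC)CC
F5 | step 3 | racemic cis-3,4-epoxy-2,2-dimethyl-5-(triisopropylsilyloxy)chromane-6-carbaldehyde | CC1(C)Oc2ccc(C=O)c(O[Si](C(C)C)(C(C)C)C(C)C)c2C3OC13
F6 | step 3 | racemic cis-3,4-epoxy-2,2-dimethyl-5-(triisopropylsilyloxy)-6-vinylchromane | CC1(C)Oc2ccc(C=C)c(O[Si](C(C)C)(C(C)C)C(C)C)c2C3OC13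
F7 | step 3 | racemic 2,2-dimethyl-5-(triisopropylsilyloxy)-6-vinylchroman-3-ol | CC1(C)Oc2ccc(C=C)c(O[Si](C(C)C)(C(C)C)C(C)C)c2CC1O
F8 | step 3 | 2,2-dimethyl-5-(triisopropylsilyloxy)-6-vinylchroman-3-one | CC1(C)Oc2ccc(C=C)c(O[Si](C(C)C)(C(C)C)C(C)C)c2CC1=O
F9 | step 5 | (3R)-3-hydroxy-2,2-dimethyl-5-(triisopropylsilyloxy)chromane-6-carbaldehyde | CC1(C)Oc2ccc(C=O)c(O[Si](C(C)C)(C(C)C)C(C)C)c2C[C@H]1O
F10 | step 5 | (3R)-2,2-dimethyl-3-(triethylsilyloxy)-5-(triisopropylsilyloxy)chromane-6-carbaldehyde | CC1(C)Oc2ccc(C=O)c(O[Si](C(C)C)(C(C)C)C(C)C)c2C[C@H]1O[Si](CC)(CC)CC
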